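The route rests on cutting the chlorinated chromone at C3–C4, O1–C2 and O1–C8a. The contiguous O1/C8–Cl/C7–O pattern on its benzo ring is the 2-F/3-Cl/4-F pattern of 3-chloro-2,4-difluorobenzoyl chloride: the fluorine ortho to the acyl group becomes the O1–C8a site and the para fluorine marks C7 for later oxygenation. In one telescoped operation the acid chloride C-acylates a morpholine enamine of the diaryl-ether arylacetaldehyde, the enaminone is hydrolysed and the enol oxygen closes the pyranone by SNAr. The enamine already carries the methyl arylacetate from which the second, 7-hydroxy isoflavone is grown afterwards with resorcinol.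

Key step: step 6

Assumption: the target has no stereocentre; the double bond of enamine 7 is (E). Both oxygens that are unmasked last are carried as methyl ethers so that a single BBr3 treatment ends the route.

Step 1
Reactants: 1 2-(3-hydroxy-4-methoxyphenyl)acetic acid (homoisovanillic acid)
Product: 2 methyl 2-(3-hydroxy-4-methoxyphenyl)acetate
Conditions: MeOH, cat. H2SO4, reflux
Reagents that add atoms: methanol (CO)
Why: Fischer esterification converts only the carboxylic acid, since a phenol is not esterified by an alcohol under acid catalysis.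

Step 2
Reactants: 2 methyl 2-(3-hydroxy-4-methoxyphenyl)acetate; 3 4-fluorobenzaldehyde
Product: 4 methyl 2-[3-(4-formylphenoxy)-4-methoxyphenyl]acetate
Conditions: K2CO3, DMF, 110 °C
Reagents that add atoms: none
Why: Nucleophilic aromatic substitution (SNAr) of the para-formyl-activated fluoride by the phenoxide should give the diaryl ether, carbonate being too weak a base to enolise the arylacetate.

Step 3
Reactants: 4 methyl 2-[3-(4-formylphenoxy)-4-methoxyphenyl]acetate
Product: 5 methyl 2-[4-methoxy-3-[4-(2-methoxyethenyl)phenoxy]phenyl]acetate (E/Z mixture)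
Conditions: Ph3P(CH2OMe)Cl, NaN(SiMe3)2, THF, −78 → 0 °C
Reagents that add atoms: (methoxymethyl)triphenylphosphonium chloride (COC[P+](c1ccccc1)(c1ccccc1)c1ccccc1.[Cl-])
Why: Wittig olefination with the preformed methoxymethylene ylide (base kept slightly below the phosphonium salt) should take the aldehyde in preference to the ester, and the E/Z ratio is irrelevant because both isomers hydrolyse to the same aldehyde.

Step 4
Reactants: 5 methyl 2-[4-methoxy-3-[4-(2-methoxyethenyl)phenoxy]phenyl]acetate
Product: 7 methyl 2-[4-methoxy-3-[4-[(E)-2-(morpholin-4-yl)ethenyl]phenoxy]phenyl]acetate, via arylacetaldehyde 6 (not isolated)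
Conditions: (a) 2 M aq HCl, THF, 45 °C; (b) morpholine, MgSO4, toluene, rt; used crude
Reagents that add atoms: morpholine (C1COCCN1)
Why: Acid-catalysed enol ether hydrolysis followed at once by enamine condensation should trap the self-condensation-prone arylacetaldehyde as the aryl-conjugated enamine, whose (E) geometry is the thermodynamic outcome of the reversible condensation.

Step 5
Reactants: 8 3-chloro-2,4-difluorobenzoic acid
Product: 9 3-chloro-2,4-difluorobenzoyl chloride
Conditions: SOCl2, cat. DMF, toluene, 80 °C; volatiles removed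
Reagents that add atoms: thionyl chloride (O=S(Cl)Cl)
Why: Acid chloride formation through the DMF-catalysed chlorosulfite pathway leaves the aryl C–F and C–Cl bonds untouched.

Step 6
Reactants: 7 methyl 2-[4-methoxy-3-[4-[(E)-2-(morpholin-4-yl)ethenyl]phenoxy]phenyl]acetate; 9 3-chloro-2,4-difluorobenzoyl chloride
Product: 12 methyl 2-[3-[4-(8-chloro-7-fluoro-4-oxochromen-3-yl)phenoxy]-4-methoxyphenyl]acetate, via aroyl enaminone 10 (not isolated), via hydroxymethylene ketone 11 (not isolated)
Conditions: (a) Et3N, CH2Cl2, 0 °C → rt; (b) 1 M aq HCl, THF, rt, aqueous phase discarded; (c) K2CO3, dry DMF, 50 °C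
Reagents that add atoms: water (O)
Why: The nucleophilic β-carbon of enamine 7 attacks the electron-poor aroyl chloride (Stork-type enamine C-acylation, the opening move of a Grohe-type cycloacylation) while Et3N takes up the HCl, so the vinylogous amide 10 should form without protonating unreacted enamine. Dilute acid then exchanges morpholine for water through the iminium ion, giving the chelated enol 11 of the β-ketoaldehyde and carrying the amine into the aqueous phase as its hydrochloride before any base is present, which should keep it from attacking either activated fluorine. With K2CO3 in dry DMF the enolate oxygen adds to the fluorine-bearing carbon ortho to the ketone and fluoride leaves from the Meisenheimer intermediate, an intramolecular SNAr that closes the six-membered pyranone ring (O1–C8a; 6-exo-trig with respect to the arene C8a=C8 bond). No stereocentre is formed. The step needs C- rather than N-acylation, which the tertiary enamine secures because N-acylation is reversible and only the C-acyl product is a stabilised push–pull enone, and it needs displacement of the 2- rather than the 4-fluorine, which the tether secures because the enolate oxygen can reach only the ortho position; the chlorine, meta to the ketone, is not activated, and dry carbonate should spare the methyl ester and avoid deformylation of 11.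

Step 7
Reactants: 12 methyl 2-[3-[4-(8-chloro-7-fluoro-4-oxochromen-3-yl)phenoxy]-4-methoxyphenyl]acetate
Product: 13 methyl 2-[3-[4-(8-chloro-7-methoxy-4-oxochromen-3-yl)phenoxy]-4-methoxyphenyl]acetate
Conditions: NaOMe, MeOH/THF, 60 °C; then AcOH, aq HCl work-up
Reagents that add atoms: sodium methoxide ([Na+].[O-]C)
Why: SNAr at C7, which is para to the C4 carbonyl and flanked by chlorine, should install the methoxy group, while methoxide in methanol leaves the methyl ester unchanged and any reversible addition at C2 reverts on acidic work-up.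

Step 8
Reactants: 13 methyl 2-[3-[4-(8-chloro-7-methoxy-4-oxochromen-3-yl)phenoxy]-4-methoxyphenyl]acetate
Product: 14 2-[3-[4-(8-chloro-7-methoxy-4-oxochromen-3-yl)phenoxy]-4-methoxyphenyl]acetic acid
Conditions: 6 M aq HCl, 1,4-dioxane, 90 °C
Reagents that add atoms: water (O)
Why: Acid-catalysed ester hydrolysis is chosen over saponification because hydroxide opens chromones, whereas the chromone, the aryl methyl ethers and the diaryl ether are stable to aqueous HCl.

Step 9
Reactants: 14 2-[3-[4-(8-chloro-7-methoxy-4-oxochromen-3-yl)phenoxy]-4-methoxyphenyl]acetic acid; 15 resorcinol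
Product: 17 8-chloro-3-[4-[5-(7-hydroxy-4-oxochromen-3-yl)-2-methoxyphenoxy]phenyl]-7-methoxychromen-4-one, via deoxybenzoin 16 (not isolated)
Conditions: (a) BF3·OEt2 (solvent), 85 °C; (b) DMF, then MsCl, 50 → 75 °C; aq NaOAc work-up
Reagents that add atoms: N,N-dimethylformamide (CN(C)C=O)
Why: BF3-promoted Friedel–Crafts acylation of resorcinol at C4 gives the 2,4-dihydroxydeoxybenzoin, whose boron-chelated activated methylene is then formylated by the Vilsmeier-type DMF/MsCl reagent and closed by the ortho hydroxyl with loss of dimethylamine (one-pot deoxybenzoin isoflavone synthesis), under conditions that aryl methyl ethers, the existing chromone and the diaryl ether tolerate.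

Step 10
Reactants: 17 8-chloro-3-[4-[5-(7-hydroxy-4-oxochromen-3-yl)-2-methoxyphenoxy]phenyl]-7-methoxychromen-4-one
Product: 18 Bisoflavolin K, 8-chloro-7-hydroxy-3-[4-[2-hydroxy-5-(7-hydroxy-4-oxochromen-3-yl)phenoxy]phenyl]chromen-4-one
Conditions: BBr3 (excess), CH2Cl2, −78 °C → rt; then MeOH/H2O
Reagents that add atoms: none
Why: Lewis-acid aryl methyl ether cleavage with BBr3 (bromide attacks the O-methyl carbon of each boron-complexed ether in an SN2 step) should free both remaining hydroxyls, while the diaryl ether, which has no sp3 carbon on oxygen, and the aryl chloride stay intact.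

Compound list
1 | 2-(3-hydroxy-4-methoxyphenyl)acetic acid (homoisovanillic acid) | OC(=O)Cc1ccc(OC)c(O)c1 | starting material
2 | methyl 2-(3-hydroxy-4-methoxyphenyl)acetate | COC(=O)Cc1ccc(OC)c(O)c1 | intermediate
3 | 4-fluorobenzaldehyde | O=Cc1ccc(F)cc1 | starting material
4 | methyl 2-[3-(4-formylphenoxy)-4-methoxyphenyl]acetate | COC(=O)Cc1ccc(OC)c(Oc2ccc(C=O)cc2)c1 | intermediate
5 | methyl 2-[4-methoxy-3-[4-(2-methoxyethenyl)phenoxy]phenyl]acetate, E/Z mixture | COC(=O)Cc1ccc(OC)c(Oc2ccc(C=COC)cc2)c1 | intermediate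
6 | methyl 2-[4-methoxy-3-[4-(2-oxoethyl)phenoxy]phenyl]acetate | COC(=O)Cc1ccc(OC)c(Oc2ccc(CC=O)cc2)c1 | intermediate (not isolated)
7 | methyl 2-[4-methoxy-3-[4-[(E)-2-(morpholin-4-yl)ethenyl]phenoxy]phenyl]acetate | COC(=O)Cc1ccc(OC)c(Oc2ccc(/C=C/N3CCOCC3)cc2)c1 | intermediate
8 | 3-chloro-2,4-difluorobenzoic acid | OC(=O)c1ccc(F)c(Cl)c1F | starting material
9 | 3-chloro-2,4-difluorobenzoyl chloride | O=C(Cl)c1ccc(F)c(Cl)c1F | intermediate
10 | methyl 2-[3-[4-[1-(3-chloro-2,4-difluorophenyl)-3-(morpholin-4-yl)-1-oxoprop-2-en-2-yl]phenoxy]-4-methoxyphenyl]acetate, geometry of the push–pull C=C not fixed | COC(=O)Cc1ccc(OC)c(Oc2ccc(C(=CN3CCOCC3)C(=O)c3ccc(F)c(Cl)c3F)cc2)c1 | intermediate (not isolated)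
11 | methyl 2-[3-[4-[(Z)-1-(3-chloro-2,4-difluorophenyl)-3-hydroxy-1-oxoprop-2-en-2-yl]phenoxy]-4-methoxyphenyl]acetate, chelated enol of the β-ketoaldehyde | COC(=O)Cc1ccc(OC)c(Oc2ccc(/C(=C/O)C(=O)c3ccc(F)c(Cl)c3F)cc2)c1 | intermediate (not isolated)
12 | methyl 2-[3-[4-(8-chloro-7-fluoro-4-oxochromen-3-yl)phenoxy]-4-methoxyphenyl]acetate | COC(=O)Cc1ccc(OC)c(Oc2ccc(-c3coc4c(Cl)c(F)ccc4c3=O)cc2)c1 | intermediate
13 | methyl 2-[3-[4-(8-chloro-7-methoxy-4-oxochromen-3-yl)phenoxy]-4-methoxyphenyl]acetate | COC(=O)Cc1ccc(OC)c(Oc2ccc(-c3coc4c(Cl)c(OC)ccc4c3=O)cc2)c1 | intermediate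
14 | 2-[3-[4-(8-chloro-7-methoxy-4-oxochromen-3-yl)phenoxy]-4-methoxyphenyl]acetic acid | OC(=O)Cc1ccc(OC)c(Oc2ccc(-c3coc4c(Cl)c(OC)ccc4c3=O)cc2)c1 | intermediate
15 | resorcinol (benzene-1,3-diol) | Oc1cccc(O)c1 | starting material
16 | 8-chloro-3-[4-[5-[2-(2,4-dihydroxyphenyl)-2-oxoethyl]-2-methoxyphenoxy]phenyl]-7-methoxychromen-4-one | O=C(Cc1ccc(OC)c(Oc2ccc(-c3coc4c(Cl)c(OC)ccc4c3=O)cc2)c1)c1ccc(O)cc1O | intermediate (not isolated)
17 | 8-chloro-3-[4-[5-(7-hydroxy-4-oxochromen-3-yl)-2-methoxyphenoxy]phenyl]-7-methoxychromen-4-one | O=c1c(-c2ccc(OC)c(Oc3ccc(-c4coc5c(Cl)c(OC)ccc5c4=O)cc3)c2)coc2cc(O)ccc12 | intermediate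
18 | Bisoflavolin K, 8-chloro-7-hydroxy-3-[4-[2-hydroxy-5-(7-hydroxy-4-oxochromen-3-yl)phenoxy]phenyl]chromen-4-one | O=c1c(-c2ccc(O)c(Oc3ccc(-c4coc5c(Cl)c(O)ccc5c4=O)cc3)c2)coc2cc(O)ccc12 | target

Total step count: 10.
Longest linear sequence: 9 steps (steps 1–4 and 6–10; step 5 is a one-step side branch).

Steps most likely to fail

Step 6. The styryl enamine may acylate sluggishly or be lost to hydrolysis before it meets the acid chloride, and the formyl carbon may be shed by retro-Claisen cleavage during the amine-for-water exchange. The fallback sets out from 4 (with 9) and comes back at 11, which is closed to 12 as in step 6; it builds the C3–C4 bond by a ketone synthesis and brings in C2 afterwards. NaBH4 in MeOH at 0 °C should reduce 4 to the benzylic alcohol methyl 2-[3-[4-(hydroxymethyl)phenoxy]-4-methoxyphenyl]acetate F1, and PBr3 in CH2Cl2 should give the benzylic bromide methyl 2-[3-[4-(bromomethyl)phenoxy]-4-methoxyphenyl]acetate F2. Zinc dust with LiCl in THF should insert to the ester-tolerant benzylzinc bromide F3, which Pd(PPh3)4 should couple with acid chloride 9 (Negishi-type acylation) to the deoxybenzoin methyl 2-[3-[4-[2-(3-chloro-2,4-difluorophenyl)-2-oxoethyl]phenoxy]-4-methoxyphenyl]acetate F4. Me2NCH(OMe)2 in toluene at 70 °C should condense at the doubly activated methylene to the dimethylamino enaminone methyl 2-[3-[4-[1-(3-chloro-2,4-difluorophenyl)-3-(dimethylamino)-1-oxoprop-2-en-2-yl]phenoxy]-4-methoxyphenyl]acetate F5; dilute aqueous HCl in THF then gives 11, and K2CO3 in dry DMF gives 12.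

Step 7. The alkoxide may add at C2 and open the pyranone ring faster than it displaces the fluoride next to the chlorine, with loss of C2 on prolonged heating. The fallback sets out from 12 and comes back at 13; it makes the C7–O bond with a non-basic hydroxide surrogate and puts the methyl group on separately. (E)-Benzaldoxime with Cs2CO3 in DMSO at 70 °C should give the O-aryl oxime methyl 2-[3-[4-[8-chloro-4-oxo-7-[(E)-benzylideneaminooxy]chromen-3-yl]phenoxy]-4-methoxyphenyl]acetate F6, which fragments in the same pot with loss of benzonitrile to the phenol methyl 2-[3-[4-(8-chloro-7-hydroxy-4-oxochromen-3-yl)phenoxy]-4-methoxyphenyl]acetate F7. MeI with K2CO3 in acetone then gives 13.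

Step 9. Acylation of resorcinol by the large acid may stall because its two Lewis-basic chromone carbonyls tie up BF3, and prolonged heating in the Lewis acid invites partial ether cleavage and unselective formylation. The fallback sets out from 14 and comes back at 18; it uses a protected resorcinol, a mixed-anhydride acylation at room temperature and a separate ring closure. Trifluoroacetic anhydride with catalytic H3PO4 and 1,3-dimethoxybenzene should give the ketone 8-chloro-3-[4-[5-[2-(2,4-dimethoxyphenyl)-2-oxoethyl]-2-methoxyphenoxy]phenyl]-7-methoxychromen-4-one F8. BCl3 in CH2Cl2 at −10 °C should remove only the methyl group ortho to the ketone by chelation, giving the 2-hydroxy ketone 8-chloro-3-[4-[5-[2-(2-hydroxy-4-methoxyphenyl)-2-oxoethyl]-2-methoxyphenoxy]phenyl]-7-methoxychromen-4-one F9; over-demethylation would be harmless, since all methyl ethers fall in the end. Me2NCH(OMe)2 in toluene at 90 °C should form the enaminone 8-chloro-3-[4-[5-[3-(dimethylamino)-1-(2-hydroxy-4-methoxyphenyl)-1-oxoprop-2-en-2-yl]-2-methoxyphenoxy]phenyl]-7-methoxychromen-4-one F10, not isolated, which cyclises with loss of dimethylamine to the trimethyl ether 8-chloro-7-methoxy-3-[4-[2-methoxy-5-(7-methoxy-4-oxochromen-3-yl)phenoxy]phenyl]chromen-4-one F11. BBr3 in CH2Cl2 then cleaves all three methyl ethers to give 18.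

Further compounds
F1 | step 6 | methyl 2-[3-[4-(hydroxymethyl)phenoxy]-4-methoxyphenyl]acetate | COC(=O)Cc1ccc(OC)c(Oc2ccc(CO)cc2)c1
F2 | step 6 | methyl 2-[3-[4-(bromomethyl)phenoxy]-4-methoxyphenyl]acetate | COC(=O)Cc1ccc(OC)c(Oc2ccc(CBr)cc2)c1
F3 | step 6 | [4-[2-methoxy-5-(2-methoxy-2-oxoethyl)phenoxy]benzyl]zinc bromide | COC(=O)Cc1ccc(OC)c(Oc2ccc(C[Zn]Br)cc2)c1
F4 | step 6 | methyl 2-[3-[4-[2-(3-chloro-2,4-difluorophenyl)-2-oxoethyl]phenoxy]-4-methoxyphenyl]acetate | COC(=O)Cc1ccc(OC)c(Oc2ccc(CC(=O)c3ccc(F)c(Cl)c3F)cc2)c1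
F5 | step 6 | methyl 2-[3-[4-[1-(3-chloro-2,4-difluorophenyl)-3-(dimethylamino)-1-oxoprop-2-en-2-yl]phenoxy]-4-methoxyphenyl]acetate | COC(=O)Cc1ccc(OC)c(Oc2ccc(C(=CN(C)C)C(=O)c3ccc(F)c(Cl)c3F)cc2)c1
F6 | step 7 | methyl 2-[3-[4-[8-chloro-4-oxo-7-[(E)-benzylideneaminooxy]chromen-3-yl]phenoxy]-4-methoxyphenyl]acetate | COC(=O)Cc1ccc(OC)c(Oc2ccc(-c3coc4c(Cl)c(O/N=C/c5ccccc5)ccc4c3=O)cc2)c1
F7 | step 7 | methyl 2-[3-[4-(8-chloro-7-hydroxy-4-oxochromen-3-yl)phenoxy]-4-methoxyphenyl]acetate | COC(=O)Cc1ccc(OC)c(Oc2ccc(-c3coc4c(Cl)c(O)ccc4c3=O)cc2)c1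
F8 | step 9 | 8-chloro-3-[4-[5-[2-(2,4-dimethoxyphenyl)-2-oxoethyl]-2-methoxyphenoxy]phenyl]-7-methoxychromen-4-one | COc1ccc(C(=O)Cc2ccc(OC)c(Oc3ccc(-c4coc5c(Cl)c(OC)ccc5c4=O)cc3)c2)c(OC)c1
F9 | step 9 | 8-chloro-3-[4-[5-[2-(2-hydroxy-4-methoxyphenyl)-2-oxoethyl]-2-methoxyphenoxy]phenyl]-7-methoxychromen-4-one | COc1ccc(C(=O)Cc2ccc(OC)c(Oc3ccc(-c4coc5c(Cl)c(OC)ccc5c4=O)cc3)c2)c(O)c1
F10 | step 9 | 8-chloro-3-[4-[5-[3-(dimethylamino)-1-(2-hydroxy-4-methoxyphenyl)-1-oxoprop-2-en-2-yl]-2-methoxyphenoxy]phenyl]-7-methoxychromen-4-one | COc1ccc(C(=O)C(=CN(C)C)c2ccc(OC)c(Oc3ccc(-c4coc5c(Cl)c(OC)ccc5c4=O)cc3)c2)c(O)c1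
F11 | step 9 | 8-chloro-7-methoxy-3-[4-[2-methoxy-5-(7-methoxy-4-oxochromen-3-yl)phenoxy]phenyl]chromen-4-one | COc1ccc2c(=O)c(-c3ccc(OC)c(Oc4ccc(-c5coc6c(Cl)c(OC)ccc6c5=O)cc4)c3)coc2c1
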